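The numbers are made up; the rest is arithmetic.

Single product is the middle of a chain, made from substrate and then coupled on to double product, so I wanted the hour at which it peaks.

| flask | substrate | gas | time | remark | temperature |
|---|---|---|---|---|---|
| Friday's | 0.21 M | 26 mM (held) | 10 h | at 100 °C until 3.0 h, from then on at 115 °C |  |
| Thursday's | 0.21 M | 26 mM (held) | 10 h |  | 115 °C |
| Tuesday's | 0.21 M | 26 mM (held) | 10 h |  | 100 °C |

    crystals ⇌ released group, rate k1*(cs1 - [released group]) while solid is left; crystals form when [released group] > cs1 (cs1 = 0.15 M, k1 = 0.0047 s⁻¹)
    coupling partner + other mono adduct → double product + released group (k2 = 0.038 M⁻¹ s⁻¹, Ea2 = 77.0 kJ mol⁻¹)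
    substrate + coupling partner → other mono adduct + released group (k3 = 0.011 M⁻¹ s⁻¹, Ea3 = 64.0 kJ mol⁻¹)
    gas ⇌ coupling partner, rate k4*(csat - [coupling partner]) (k4 = 2.4 × 10⁻⁴ s⁻¹, csat = 26 mM)
    substrate + coupling partner → single product + released group (k5 = 0.014 M⁻¹ s⁻¹, Ea5 = 58.0 kJ mol⁻¹)
    coupling partner + single product → double product + released group (k6 = 0.018 M⁻¹ s⁻¹, Ea6 = 58.0 kJ mol⁻¹)
    (constants at 100 °C)

- for released group the crystals are counted in
- as a solid, counted per litre of solution: crystals
- at the start none of coupling partner is dissolved
- the list of constants is for 100 °C, to be carried to other temperatures by the activation energies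

- the flask with the highest amount of single product, in percent of the substrate charged ("all alike" if they lie within 1.5 percentage points) (Friday's / Thursday's / Tuesday's / all alike)
- final single product, as a percentage of the substrate charged, in Friday's
- final single product, as a percentage of the substrate charged, in Thursday's
- final single product, as a percentage of the substrate charged, in Tuesday's

I began with Tuesday's. In the first instants no coupling partner was dissolved. Gas transfer has a time of 69.4 min, while substrate consumes dissolved coupling partner with a lifetime of 190 s, far shorter, so I expected it to rest at a low level and the gas to set the pace: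

dissolved level = 1.14 mM
feed = 0.0215 M h⁻¹

In the middle of the run, each coupling spends one coupling partner. Single product peaks when it is used as fast as it is made, so at the peak it stands to substrate as step 5 to step 6, 0.778. Dissolved coupling partner cancels from these ratios, which gave me for Tuesday's:

r = k6/(k3+k5) = 0.720
substrate at the peak = r^(1/(1−r)) = 30.9%
single product at the peak = 24.1%
other mono adduct at the peak = 12.0%

Every substrate gone costs two coupling partners, less one for each mono adduct still standing:

need per substrate charged = 1.02

At the end comes the quantity I carried, the gas hours to the peak, which is the need times the charge, divided by the feed: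

gas hours to the peak = 9.98 h

That is about the 10 h allowed, so I put Tuesday's at its top. At 115 °C, steps 5 and 6 both speed up 2.1-fold, and step 3 gains a further 1.08-fold on them. Thursday's peak thus moved to 23.6%, only 0.50 percentage points lower. Taking each flask as near its top at 10 h, I reckoned the three alike, with Friday's between the other two.

The forecast said all alike, with 23.7% for Friday's, 23.6% for Thursday's and 24.1% for Tuesday's, holding that “Each flask therefore ends close to the single-product maximum”.

The flasks came out all alike: 23.8% in Friday's, 23.6% in Thursday's and 24.1% in Tuesday's.

Tuesday's ended with 31.5% of its substrate left against my 30.9%, and its released group and crystals came to 0.212 M against the 0.214 M I had reckoned for the peak. The neighbouring flask, Tuesday's with 0.13 M of substrate, has the same reckoned need per substrate, but with its full charge I put its dissolved level at 1.79 mM. That gave me 6.35 h of gas hours to its peak, shorter than the 10 h. That flask ended with 11% of its substrate left, below the 30.9% I had reckoned for the peak, and with 18.8% of single product.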